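Count turnovers before reading any rate.

| flask | substrate | reagent | free catalyst | remark | time |
|---|---|---|---|---|---|
| theta | 2 mM | 0.50 equiv | 14 mol% | the very flask that is asked about, followed so far |  |
| zeta | 2 mM | 0.50 equiv | 9.4 mol% | run made earlier |  |
| flask | 2.0 mM | 0.500 equiv | 14 mol% |  | 4.0 min |

- where most of what was charged as substrate, at 4.0 min is found (product / catalyst intermediate C / catalyst intermediate B / catalyst intermediate D / catalyst intermediate A / substrate)
- the largest share itself, whichever of these holds it, in percent of the substrate charged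



In the flask, the reagent charged over the catalyst charged came to 3.57. I named this N, the turnover allowance: the full cycles each catalyst can make if every product costs one reagent. But that condition needed testing against the runs.

| run | time / s | catalyst intermediate B / % | catalyst intermediate A / % | catalyst intermediate D / % | product / % | catalyst intermediate C / % | substrate / % |
|---|---|---|---|---|---|---|---|
| theta | 10.0 | 2.4 | 4.1 | 2.5 | 7.5 | 1.1 | 83.3 |
| theta | 15.0 | 2.1 | 1.8 | 4.6 | 12.3 | 2.0 | 77.7 |
| theta | 25.0 | 1.7 | 5.1 | 2.4 | 26.8 | 0.3 | 67.0 |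
| theta | 40.0 | 1.6 | 5.9 | 2.6 | 38.2 | 1.0 | 52.7 |
| theta | 50.0 | 1.9 | 9.5 | 0.5 | 45.6 | 0 | 45.8 |
| zeta | 10.0 | 2.4 | 2.8 | 3.5 | 6.1 | 0 | 87.7 |
| zeta | 20.0 | 2.2 | 2.3 | 0.9 | 13.8 | 1.1 | 79.1 |
| zeta | 30.0 | 2.8 | 1.2 | 2.2 | 18.5 | 2.0 | 70.9 |
| zeta | 50.0 | 0.5 | 2.4 | 0.1 | 33.7 | 1.6 | 58.8 |
| zeta | 80.0 | 0 | 7.9 | 2.2 | 47.8 | 0.2 | 45.3 |
| zeta | 90.0 | 0.8 | 8.2 | 1.3 | 49.2 | 1.2 | 44.3 |

(each reading ± 1 percentage point)

So I went to the zeta run, whose allowance was 5.32. At 90.0 s its product reading of 49.2%, after 47.8% at 80.0 s, came to 5.23 turnovers. Catalyst intermediate A read 8.2% against a loading of 9.4 mol%. So I took the reagent as the limiting reagent and intermediate A as the resting state.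

The theta run, which is this flask followed so far, read 3.26 turnovers at 50.0 s, so about 0.314 remained. At its average pace of 0.0651 s⁻¹, I estimated that at 4.82 s, a figure that takes no account of any slowing as the reagent falls, but 190 s were still to come. I therefore reckoned product at 50.0%, and substrate at 36.0% once 14.0% sat in intermediate A, which puts product ahead.

The forecast also said product at 50%, holding that “the catalyst parks as A, with substrate bound and waiting for reagent”.

The flask gave product at 50.0%, with substrate at 36.0% and intermediate A at 14.0%.

    catalyst intermediate D → free catalyst + product (k = 0.340 s⁻¹)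
    catalyst intermediate B ⇌ catalyst intermediate C (K = 1.10, k = 0.340 s⁻¹)
    reagent + catalyst intermediate A → catalyst intermediate B (k = 630 M⁻¹ s⁻¹)
    catalyst intermediate C → by-product + catalyst intermediate D (k = 2.80 s⁻¹)
    substrate + free catalyst → catalyst intermediate A (k = 200 M⁻¹ s⁻¹)

In this flask, reagent stood at 0% by 2.00 min, when product had reached 50.0%. In the neighbour flask charged with 0.300 equiv of reagent, N was 2.14, which times the loading gives 30.0%, and that flask ended with 30.0% product and 56.0% substrate.

All runs were generated by integration for substances that don't exist, and the scatter is random.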